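**Plan**

- Retrosynthesis: the three aryl O–Me bonds are cut first, then the O1–C2 bond of each pyranone ring (ring C of both isoflavone units), then both C3–aryl bonds (C3–C1' and C3''–C1''') by a retro-1,2-aryl shift. This leads to an unsymmetrical bis-chalcone, which is cut at its two Cα=Cβ bonds and at the diaryl ether C–O bond.
- Forward: two MOM-protected acetophenones are made (from paeonol and from 2-chlororesorcinol). The first enone is formed with isovanillin, the diaryl ether is joined by fluoride displacement on 4-fluorobenzaldehyde, and the second enone completes the chain.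
- Both aryl groups are then moved from Cβ to Cα in one operation by anodically generated trivalent iodine in methanol. Acid closes both pyranone rings together, and demethylation ends the route.
- Enabling feature: C1' of ring B has the 4'-oxygen para to it and C1''' of the phenoxy ring has the diaryl ether oxygen para to it, so each ring can bridge Cα and Cβ as a phenonium ion and migrate.
- Stereochemistry: the target has no stereocentre. Both E-enones arise under thermodynamic control, and the two sp3 centres made in the key step are erased when C2=C3 forms.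

Key step: step 8

Remark: the sp3 centres in 8, 12, 14, 15, 16 and 17 arise without control, so each SMILES shows one stereoisomer of a racemic or diastereomeric mixture. In 14 the isovanillin-derived enone is assumed to react first, which does not change the outcome.

**Route**

Step 1
Reactants: 1 2-chlororesorcinol
Product: 2 1-(3-chloro-2,4-dihydroxyphenyl)ethan-1-one
Conditions: AcOH (2 equiv), BF3·OEt2, 90 °C; aq. NaOAc work-up
Reagents that add atoms: acetic acid, CC(=O)O
Why: Friedel–Crafts (Nencki-type) C-acylation with BF3-activated acetic acid goes to C4, which is ortho to one hydroxyl and para to the other and identical with C6 by symmetry, so a single ketone is expected.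

Step 2
Reactants: 2 1-(3-chloro-2,4-dihydroxyphenyl)ethan-1-one
Product: 3 1-(3-chloro-2-hydroxy-4-methoxyphenyl)ethan-1-one
Conditions: MeI (1.05 equiv), K2CO3 (1.1 equiv), acetone, rt to 40 °C
Reagents that add atoms: iodomethane, CI
Why: Williamson etherification should select the 4-OH because the 2-OH is held in a hydrogen bond to the ketone and is the weaker acid and nucleophile, the same selectivity that turns resacetophenone into paeonol.

Step 3
Reactants: 3 1-(3-chloro-2-hydroxy-4-methoxyphenyl)ethan-1-one
Product: 4 1-[3-chloro-4-methoxy-2-(methoxymethoxy)phenyl]ethan-1-one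
Conditions: NaH (1.1 equiv), MOMCl (1.2 equiv), DMF, 0 °C to rt
Reagents that add atoms: chloromethyl methyl ether (MOMCl), COCCl
Why: Full deprotonation with NaH breaks the chelate and the phenoxide is O-alkylated by MOMCl (Williamson-type acetal formation), while one equivalent of base leaves the methyl ketone untouched.

Step 4
Reactants: 5 paeonol, 1-(2-hydroxy-4-methoxyphenyl)ethan-1-one
Product: 6 1-[4-methoxy-2-(methoxymethoxy)phenyl]ethan-1-one
Conditions: NaH (1.1 equiv), MOMCl (1.2 equiv), DMF, 0 °C to rt
Reagents that add atoms: chloromethyl methyl ether (MOMCl), COCCl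
Why: The same phenoxide O-alkylation as in step 3 masks the ortho phenol as a base-stable, acid-labile acetal.

Step 5
Reactants: 6 1-[4-methoxy-2-(methoxymethoxy)phenyl]ethan-1-one; 7 isovanillin (3-hydroxy-4-methoxybenzaldehyde)
Product: 9 (E)-3-(3-hydroxy-4-methoxyphenyl)-1-[4-methoxy-2-(methoxymethoxy)phenyl]prop-2-en-1-one, via aldol adduct 8 (not isolated)
Conditions: KOH (50% aq., 4 equiv), EtOH, rt; then AcOH to pH 6 at 0 °C
Reagents that add atoms: none
Why: Claisen–Schmidt condensation, in which the enolate of 6 adds to the aldehyde and aldol 8 loses water by E1cB to the thermodynamically favoured E-enone; the phenoxide of isovanillin is meta to the formyl group and hardly deactivates it, and MOM ethers are stable to hydroxide.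

Step 6
Reactants: 9 (E)-3-(3-hydroxy-4-methoxyphenyl)-1-[4-methoxy-2-(methoxymethoxy)phenyl]prop-2-en-1-one; 10 4-fluorobenzaldehyde
Product: 11 4-[2-methoxy-5-[(E)-3-[4-methoxy-2-(methoxymethoxy)phenyl]-3-oxoprop-1-enyl]phenoxy]benzaldehyde
Conditions: Cs2CO3 (1.5 equiv), 10 (1.2 equiv), DMF, 80 °C
Reagents that add atoms: none
Why: Nucleophilic aromatic substitution by addition–elimination, in which the para-formyl group activates the C–F carbon toward the caesium phenoxide of 9, while the enone has no enolisable position and the MOM ether is base-stable.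

Step 7
Reactants: 11 4-[2-methoxy-5-[(E)-3-[4-methoxy-2-(methoxymethoxy)phenyl]-3-oxoprop-1-enyl]phenoxy]benzaldehyde; 4 1-[3-chloro-4-methoxy-2-(methoxymethoxy)phenyl]ethan-1-one
Product: 13 (E)-1-[3-chloro-4-methoxy-2-(methoxymethoxy)phenyl]-3-[4-[2-methoxy-5-[(E)-3-[4-methoxy-2-(methoxymethoxy)phenyl]-3-oxoprop-1-enyl]phenoxy]phenyl]prop-2-en-1-one (unsymmetrical bis-chalcone), via aldol adduct 12 (not isolated)
Conditions: 4 (1.0 equiv), KOH (50% aq., 3 equiv), EtOH–THF, 0 °C to rt
Reagents that add atoms: none
Why: Second Claisen–Schmidt condensation, in which the aryl aldehyde is the most electrophilic acceptor and the only one consumed irreversibly (aldol 12 dehydrates to the E-enone), so with one equivalent of 4 at room temperature it should outrun conjugate addition to the enone already present.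

Step 8
Reactants: 13 unsymmetrical bis-chalcone
Product: 15 1-[3-chloro-4-methoxy-2-(methoxymethoxy)phenyl]-2-[4-[5-[1,1-dimethoxy-3-[4-methoxy-2-(methoxymethoxy)phenyl]-3-oxopropan-2-yl]-2-methoxyphenoxy]phenyl]-3,3-dimethoxypropan-1-one (bis-acetal; mixture of diastereomers), via mono-rearranged acetal enone 14 (not isolated)
Conditions: (a) 4-iodotoluene (3 equiv), Bu4NBF4, CF3CH2OH, glassy-carbon anode, Pt cathode, undivided cell, constant current, 2.2 F per mol of iodide, rt, 13 absent; (b) current off, solution added to 13, MeOH–CH2Cl2, CH3SO3H (0.5 equiv), 0 °C to rt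
Reagents that add atoms: methanol, CO
Why: Proposed new method: two-electron anodic oxidation of 4-iodotoluene in trifluoroethanol gives TolI(OCH2CF3)2, which after acid-assisted ligand exchange adds as an electrophile to each enone C=C while methanol attacks the benzylic β-carbon; the α-C–I bond then ionises with participation of the β-aryl group (phenonium ion), the aryl group ends up on the α-carbon, 4-iodotoluene is released and methanol traps the oxocarbenium ion as the dimethyl acetal. The closest known reaction type is the oxidative 1,2-aryl migration of chalcones to 2-aryl-3,3-dimethoxypropan-1-ones with stoichiometric PhI(OH)OTs, PhI(OAc)2/acid or Tl(NO3)3 in methanol, and anodically made aryl iodine dialkoxides are established ex-cell oxidants for alkenes; their use for this rearrangement, and at two enones of one molecule, is the untested part. No ring is closed in this step. The two new stereocentres (the α-carbons, the future C3 of each isoflavone unit) form without any controlling element as a mixture of diastereomers, which is acceptable because both become sp2 in step 9. The selectivity needed is aryl migration over aroyl migration and over plain α,β-dimethoxylation, and it is secured by the oxygen para to the migrating carbon on each ring (4'-OMe on ring B, the diaryl ether oxygen on the phenoxy ring). Making the oxidant before the substrate is added keeps the electron-rich bis-chalcone away from the anode, and the MOM ethers keep the ortho phenols from being oxidised or closing to flavanones.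

Step 9
Reactants: 15 bis-acetal
Product: 18 8-chloro-7-methoxy-3-[4-[2-methoxy-5-(7-methoxy-4-oxochromen-3-yl)phenoxy]phenyl]chromen-4-one, via bis-phenol bis-acetal 16 (not isolated), via bis(2-methoxyisoflavanone) 17 (not isolated)
Conditions: conc. HCl (10% v/v), MeOH–THF, 60 °C
Reagents that add atoms: none
Why: Acid-catalysed acetal chemistry throughout, in which the MOM ethers are methanolysed, each freed phenol attacks the oxocarbenium ion of its dimethyl acetal (6-exo-trig) to give the 2-methoxyisoflavanone, and loss of methanol across C2–C3 gives the pyranone, the usual end of the chalcone-rearrangement route to isoflavones.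

Step 10
Reactants: 18 8-chloro-7-methoxy-3-[4-[2-methoxy-5-(7-methoxy-4-oxochromen-3-yl)phenoxy]phenyl]chromen-4-one
Product: 19 Bisoflavolin K, 8-chloro-7-hydroxy-3-[4-[2-hydroxy-5-(7-hydroxy-4-oxochromen-3-yl)phenoxy]phenyl]chromen-4-one
Conditions: BBr3 (10 equiv), CH2Cl2, −78 °C to rt; then MeOH/H2O
Reagents that add atoms: none
Why: BBr3 cleaves aryl methyl ethers by Lewis-acid activation and bromide SN2 attack at methyl, while the diaryl ether, the aryl chloride and the pyranone rings are inert to it, as is usual for methoxyisoflavones.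

**Compound list**

1 | 2-chlororesorcinol | Oc1cccc(O)c1Cl | starting material
2 | 1-(3-chloro-2,4-dihydroxyphenyl)ethan-1-one | CC(=O)c1ccc(O)c(Cl)c1O | intermediate
3 | 1-(3-chloro-2-hydroxy-4-methoxyphenyl)ethan-1-one | CC(=O)c1ccc(OC)c(Cl)c1O | intermediate
4 | 1-[3-chloro-4-methoxy-2-(methoxymethoxy)phenyl]ethan-1-one | CC(=O)c1ccc(OC)c(Cl)c1OCOC | intermediate
5 | paeonol, 1-(2-hydroxy-4-methoxyphenyl)ethan-1-one | CC(=O)c1ccc(OC)cc1O | starting material
6 | 1-[4-methoxy-2-(methoxymethoxy)phenyl]ethan-1-one | CC(=O)c1ccc(OC)cc1OCOC | intermediate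
7 | isovanillin, 3-hydroxy-4-methoxybenzaldehyde | COc1ccc(C=O)cc1O | starting material
8 | 3-hydroxy-3-(3-hydroxy-4-methoxyphenyl)-1-[4-methoxy-2-(methoxymethoxy)phenyl]propan-1-one (aldol adduct, racemic, not isolated) | COCOc1cc(OC)ccc1C(=O)C[C@@H](O)c1ccc(OC)c(O)c1 | intermediate
9 | (E)-3-(3-hydroxy-4-methoxyphenyl)-1-[4-methoxy-2-(methoxymethoxy)phenyl]prop-2-en-1-one | COCOc1cc(OC)ccc1C(=O)/C=C/c1ccc(OC)c(O)c1 | intermediate
10 | 4-fluorobenzaldehyde | O=Cc1ccc(F)cc1 | starting material
11 | 4-[2-methoxy-5-[(E)-3-[4-methoxy-2-(methoxymethoxy)phenyl]-3-oxoprop-1-enyl]phenoxy]benzaldehyde | COCOc1cc(OC)ccc1C(=O)/C=C/c1ccc(OC)c(Oc2ccc(C=O)cc2)c1 | intermediate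
12 | (E)-3-[3-[4-[3-[3-chloro-4-methoxy-2-(methoxymethoxy)phenyl]-1-hydroxy-3-oxopropyl]phenoxy]-4-methoxyphenyl]-1-[4-methoxy-2-(methoxymethoxy)phenyl]prop-2-en-1-one (aldol adduct, racemic, not isolated) | COCOc1cc(OC)ccc1C(=O)/C=C/c1ccc(OC)c(Oc2ccc([C@@H](O)CC(=O)c3ccc(OC)c(Cl)c3OCOC)cc2)c1 | intermediate
13 | (E)-1-[3-chloro-4-methoxy-2-(methoxymethoxy)phenyl]-3-[4-[2-methoxy-5-[(E)-3-[4-methoxy-2-(methoxymethoxy)phenyl]-3-oxoprop-1-enyl]phenoxy]phenyl]prop-2-en-1-one (bis-chalcone, both alkenes E) | COCOc1cc(OC)ccc1C(=O)/C=C/c1ccc(OC)c(Oc2ccc(/C=C/C(=O)c3ccc(OC)c(Cl)c3OCOC)cc2)c1 | intermediate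
14 | (E)-1-[3-chloro-4-methoxy-2-(methoxymethoxy)phenyl]-3-[4-[5-[1,1-dimethoxy-3-[4-methoxy-2-(methoxymethoxy)phenyl]-3-oxopropan-2-yl]-2-methoxyphenoxy]phenyl]prop-2-en-1-one (mono-rearranged, racemic, not isolated) | COCOc1cc(OC)ccc1C(=O)[C@@H](C(OC)OC)c1ccc(OC)c(Oc2ccc(/C=C/C(=O)c3ccc(OC)c(Cl)c3OCOC)cc2)c1 | intermediate
15 | 1-[3-chloro-4-methoxy-2-(methoxymethoxy)phenyl]-2-[4-[5-[1,1-dimethoxy-3-[4-methoxy-2-(methoxymethoxy)phenyl]-3-oxopropan-2-yl]-2-methoxyphenoxy]phenyl]-3,3-dimethoxypropan-1-one (bis-acetal, one diastereomer drawn) | COCOc1cc(OC)ccc1C(=O)[C@@H](C(OC)OC)c1ccc(OC)c(Oc2ccc([C@H](C(OC)OC)C(=O)c3ccc(OC)c(Cl)c3OCOC)cc2)c1 | intermediate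
16 | 1-(3-chloro-2-hydroxy-4-methoxyphenyl)-2-[4-[5-[3-(2-hydroxy-4-methoxyphenyl)-1,1-dimethoxy-3-oxopropan-2-yl]-2-methoxyphenoxy]phenyl]-3,3-dimethoxypropan-1-one (MOM-free bis-acetal, one diastereomer drawn, not isolated) | Oc1cc(OC)ccc1C(=O)[C@@H](C(OC)OC)c1ccc(OC)c(Oc2ccc([C@H](C(OC)OC)C(=O)c3ccc(OC)c(Cl)c3O)cc2)c1 | intermediate
17 | 8-chloro-2,7-dimethoxy-3-[4-[5-(2,7-dimethoxy-4-oxochroman-3-yl)-2-methoxyphenoxy]phenyl]chroman-4-one (bis(2-methoxyisoflavanone), one diastereomer drawn, not isolated) | COc1ccc2c(c1)O[C@H](OC)[C@@H](c1ccc(OC)c(Oc3ccc([C@H]4[C@@H](OC)Oc5c(Cl)c(OC)ccc5C4=O)cc3)c1)C2=O | intermediate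
18 | 8-chloro-7-methoxy-3-[4-[2-methoxy-5-(7-methoxy-4-oxochromen-3-yl)phenoxy]phenyl]chromen-4-one | COc1ccc2c(c1)occ(-c1ccc(OC)c(Oc3ccc(-c4coc5c(Cl)c(OC)ccc5c4=O)cc3)c1)c2=O | intermediate
19 | Bisoflavolin K, 8-chloro-7-hydroxy-3-[4-[2-hydroxy-5-(7-hydroxy-4-oxochromen-3-yl)phenoxy]phenyl]chromen-4-one (no stereocentre) | O=c1c(-c2ccc(O)c(Oc3ccc(-c4coc5c(Cl)c(O)ccc5c4=O)cc3)c2)coc2cc(O)ccc12 | target

**Step count and risks**

Total step count: 10. Longest linear sequence: 7 steps (paeonol through steps 4–10, or 2-chlororesorcinol through steps 1–3 and 7–10).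

Steps most likely to fail:

1. Step 8. The electrogenerated trivalent iodine species may engage the enones too slowly, stop after one migration, or oxidise the electron-rich aryl ether rings instead; early MOM loss could also divert material to flavanones. Fallback (from 13, returning at 18): the same C3-aryl skeleton is reached by an aroyl shift instead of an aryl shift. Weitz–Scheffer epoxidation of both enones of 13 (H2O2, NaOH, MeOH–THF, 0 °C) should give the bis(trans-epoxy ketone) F1. BF3·OEt2 in CH2Cl2 at 0 °C opens each oxirane at the benzylic carbon and the aroyl group migrates, giving the bis(2-aryl-3-oxopropanal) F2, which has the connectivity of 15 at the aldehyde oxidation level. Methanolic HCl as in step 9 then removes the MOM groups and cyclodehydrates to 18; MOM loss during the BF3 stage would be harmless because the freed phenol closes to the same ring.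

2. Step 7. The enolate of 4 may add in conjugate fashion to the enone already present, or retro-aldol exchange may scramble the two halves under the reversible hydroxide conditions. Fallback (from 4 and 11, returning at 13): a directed aldol under kinetic control. Ketone 4 is converted to its lithium enolate with LiN(SiMe3)2 in THF at −78 °C and treated with 11; quenching cold with AcOH should allow aldol 12 to be isolated. MsCl/Et3N in CH2Cl2 at 0 °C gives the benzylic mesylate F3, which on addition of DBU eliminates to the E-enone 13.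

3. Step 6. The chalcone may degrade by phenoxide conjugate addition to another enone or by retro-aldol cleavage at the temperature needed for fluoride displacement. Fallback (from 9, returning at 11): Chan–Lam oxidative coupling of phenol 9 with commercial 4-formylphenylboronic acid (Cu(OAc)2, pyridine, 4 Å molecular sieves, CH2Cl2, air, rt) forms the same diaryl ether at room temperature without carbonate base. No compound outside the list is made (F0).

**Further compounds**

F1 | step 8 | bis(trans-epoxy ketone) of 13, both enone C=C bonds replaced by trans-oxirane rings (one diastereomer drawn) | COCOc1cc(OC)ccc1C(=O)[C@H]1O[C@@H]1c1ccc(OC)c(Oc2ccc([C@@H]3O[C@H]3C(=O)c3ccc(OC)c(Cl)c3OCOC)cc2)c1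
F2 | step 8 | bis(2-aryl-3-oxopropanal), 15 with each CH(OMe)2 group replaced by CHO (labile centres, one diastereomer drawn) | COCOc1cc(OC)ccc1C(=O)[C@@H](C=O)c1ccc(OC)c(Oc2ccc([C@H](C=O)C(=O)c3ccc(OC)c(Cl)c3OCOC)cc2)c1
F3 | step 7 | methanesulfonate of aldol 12 at its benzylic hydroxyl (racemic) | COCOc1cc(OC)ccc1C(=O)/C=C/c1ccc(OC)c(Oc2ccc([C@@H](OS(C)(=O)=O)CC(=O)c3ccc(OC)c(Cl)c3OCOC)cc2)c1
F0 | step 6 | none | none
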